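In a one-step world, where electrophile and nucleophile give target, the target gained equals the electrophile lost, so the rate of the one over the rate of the other is one at each moment and time drops out.

| flask | electrophile | nucleophile | free base | remark | time |
|---|---|---|---|---|---|
| gamma | 15 mM | 22.5 mM | 6.8 mM | run made earlier |  |
| north | 15 mM | 22.5 mM | 20.0 mM |  | 2.5 min |
| east | 15 mM | 22.5 mM | 16.0 mM |  | 2.5 min |
| south-east | 15 mM | 22.5 mM | 12.0 mM |  | 2.5 min |

gamma run (percent of the electrophile charged)

| time / s | electrophile / % | target / % |
|---|---|---|
| 10.0 | 15.0 | 76.0 |
| 15.0 | 9.3 | 79.5 |
| 20.0 | 5.4 | 80.0 |
| 30.0 | 4.4 | 84.7 |
| 50.0 | 3.4 | 86.5 |
| 80.0 | 2.9 | 87.6 |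

(scatter of a reading: 1 percentage point)

- part of the electrophile that has reacted at the end, north
- part of the electrophile that has reacted at the end, east
- part of the electrophile that has reacted at the end, south-east
- what raising the concentration of free base from its lowest to its highest value here does to the part of the electrophile that has reacted (changes below 5 percentage points count as none) (it falls / no change / it rises)

- a reading or a percentage of target counts all its forms, free or not
- what has gone from electrophile into another species counts as reacted, even if it can come back
- no earlier run changes the charge of free base; that part of a forecast is a guess
- a reading of electrophile is of its free form alone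

In gamma, between 30.0 s and 80.0 s, the readings of free electrophile fall by 1.5 percentage points while those of target rise by 2.9 points, a larger gain than loss, so, if this gap is more than scatter, target is being fed from a store that the electrophile reading does not show. If that store keeps step with the free electrophile, the rate ratio equals one plus the simulated parts per free part, and this first way gives 0.933.

The second way counts the store directly in gamma. Summed over the readings from 30.0 s on, it gives 2.85, the parking ratio: parts of the charge neither free electrophile nor target per part of free electrophile. The two ways part, and the first one cheats, because the scatter of a difference of two readings is 1.4 points, about as large as the fall it divides by. I keep the counted ratio.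

The readings of the fraction not yet target in gamma drain at 0.00420 s⁻¹, and if that rate holds I reckon 9.24% left at 2.5 min. Of this, one part in one plus the parking ratio is free, 2.40%, so I reckon 97.6% reacted. Taking more free base as no hindrance, which is a guess, I use this one figure for north, east and south-east; the room left is smaller than the margin, so I expect no change. The forecast gives 99%, 98.7% and 98.3% with no change, holding that “The ceiling keeps any change below 5 points”, and its figures lie above mine.

The flasks give 99.5% in north, 99.4% in east and 99.2% in south-east, a spread of 0.33 points, so no change.

    nucleophile + acid set free ⇌ protonated nucleophile, settled at all times (K = 67000 L mol⁻¹)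
    electrophile ⇌ dormant form (K = 2.20, k = 0.0320 s⁻¹)
    2 nucleophile → self-condensation product (k = 0.590 L mol⁻¹ s⁻¹)
    electrophile + nucleophile → acid set free + target (k = 22.0 L mol⁻¹ s⁻¹)
    electrophile + target ⇌ idle adduct, settled at all times (K = 16.0 L mol⁻¹)
    acid set free + free base ⇌ salt of the base, settled at all times (K = 1.40 × 10⁵ L mol⁻¹)

In south-east the step with nucleophile, taken alone, has a half-life for electrophile of 1.4 s at the charged amounts, shorter than the 0.36 min of the forward step into the dormant form taken alone, and at 2.50 min that dormant form is the resting state, 3.56% against 0.825% free. In the neighbour of south-east charged with 60 mM of electrophile, nucleophile at 0.375 equiv is the limiting reagent, with 0.071% of its charge left unbound, and target stands at 31.3%. The parking ratio then gives 17.8% free electrophile in that neighbour, and it holds 19.9%.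

The earlier runs and the new flask are calculated with constants of no real substance; scatter was added.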